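Compound numbers are fixed by the steps below and used throughout.

## Analysis of the target

The target (19, CNP0279305.0, C34H26O6) is an unsymmetrical dimer of two 2-(2-phenylethyl)chromen-4-ones. Unit A is a 7-hydroxychromone (benzene ring A fused to pyranone A) bonded through C6 to C5' of unit B, an 8'-hydroxychromone (benzene ring B fused to pyranone B). There is no stereocentre, and the C6–C5' axis has only one ortho substituent on each ring (the C7 hydroxyl; C4a' with its peri carbonyl C4'=O), so rotation should be fast and no configuration has to be controlled. The sensitive groups are the two γ-pyranones, which are vinylogous esters that hydroxide or alkoxide can open at C2 or C2' and whose CH2 groups on C2 and C2' are vinylogously acidic, and the two phenols, which must stay masked through organometallic and Lewis-acid steps. The difficulty is that the halves are joined at non-equivalent positions, which rules out any dimerisation, and that ring B is substituted on four neighbouring carbons: C8' (O), C8a' (O), C4a' (acyl) and C5' (aryl). C5' lies peri to the C4' carbonyl, so a cross-coupling at C5' of a finished chromone, or an acylation at C4a' of a finished biaryl, would each have to take place beside a bulky neighbour. The plan rests on the fact that the biaryl carbon C5' and the acyl-bearing carbon C4a' are adjacent on ring B, with the oxygen-bearing C8a' on the other side of C4a'. That is the pattern left when a carbon nucleophile and a carbon electrophile add across an aryne whose triple bond is flanked by a methoxy group. Ring A is the easy half, since the oxygens on C7 and C8a both direct an electrophile to C4a.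

## Retrosynthetic reasoning

**19 back to 18.** The two phenolic O–H bonds are traced back to O–CH3 bonds. Methyl ethers survive arylmagnesium reagents, Lewis acids, hydride base and hot acid, so one protecting group serves the whole route and a single double ether cleavage ends it.

**18 back to 17, then to 15 and 16.** Pyranone A is opened at O1–C2 to the 1,3-diketone 17, and 17 is cut at C2–C3 into methyl ketone 15 and ester 16. This is the standard chromone assembly, and it brings in the phenethyl chain of unit A with the ester. The forward condensation has to run in the presence of the finished pyranone B, which is the main concern of the late stage.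

**15 back to 14 and 13.** The C4a–C4 bond is cut as a Friedel–Crafts acetylation of 13. C4a is para to the C7 ether and ortho to the C8a ether, so both donors point to it, while ring B is deactivated by its carbonyl. The C8a methyl group, now beside a ketone, is then removed selectively by chelation to give 15.

**13 back to 11 and 10.** Pyranone B is opened at O1'–C2' to the ortho-hydroxyaryl ynone 11, which comes from the methyl ether 10 by the same chelation-controlled cleavage. The ynone already holds C4', C3', C2' and the phenethyl chain at the correct oxidation level, so the forward step only needs a 6-endo attack of the C8a' oxygen.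

**10 back to 2, 6 and 5 (through 7, 8 and 9).** Two bonds on neighbouring carbons of ring B are cut together: C6–C5' and C4a'–C4'. Cutting only the biaryl bond would demand a coupling next to the acyl group. Cutting only the acyl bond would demand functionalisation of a position squeezed between an ether and an aryl group, where directed metalation of the biaryl would prefer the open C7' site. Treating C5'≡C4a' as the aryne 8 avoids both problems: the aryl group of 2 enters at C5', the resulting arylmagnesium 9 at C4a' is acylated by 5, and the C8a' methoxy group fixes the orientation. The forward reaction must generate 8 from 6 through 7 in the presence of 2 and must deliver the carbonyl carbon to a hindered carbanion.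

**2 back to 1, and 5 back to 3 (through 4).** The Grignard reagent 2 comes from the bromide 1 by magnesium insertion. The amide 5 comes in one operation from the alkyne 3 by deprotonation to 4 and capture with the carbamoyl chloride that carries the N-methoxy-N-methyl group.

## Alternatives that were turned down

**Alternative 1: propargyl ether rearrangement onto C4a'.**
- Disconnection: C4'–C4a' and O1'–C2' of pyran ring B, leading back to the aryl propargyl ether A2. In A2 unit A is already a chromone, the biaryl bond exists, and the C8a' oxygen carries a 5-phenylpent-1-yn-3-yl group.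
- Key step: heating A2 should trigger a [3,3] shift of the alkyne terminus to C4a' (the only free ortho position, since C8' carries a methoxy group). Enolisation, a 1,5-hydrogen shift and an oxa-6π ring closure then give the racemic 2H-chromene A1.
- For: the C–C bond at the crowded C4a' forms intramolecularly under neutral conditions, with no regiochemical question. The biaryl bond can be made earlier by an unhindered cross-coupling because C4a' is still unsubstituted. On the certainty of the C4a' bond this plan is at least as strong as the chosen one.
- Against: A1 is at the wrong oxidation level. C4' must still be oxidised to a ketone and the transient C2' stereocentre erased by dehydrogenation, which means two or three redox operations on a molecule holding an electron-rich arene and a pyranone. Making A2 requires O-alkylation of a flanked phenol with a secondary propargylic electrophile. Pyranone A must survive the thermolysis.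
- Comparison: the chosen route gives ketone 10 with C4' at the final oxidation level and the whole carbon chain of pyranone B in the same step that makes the biaryl bond, which saves those redox operations.

**Alternative 2: benzannulation that grows ring A on ring B.**
- Disconnection: benzene ring A itself, leading back to the diazo enone A4 (a ring B arene carrying a 4-diazo-3-oxobut-1-enyl chain at C5' and an ester at C4a') and ethoxyethyne A5.
- Key step: irradiation of A4 should give an aryl-substituted vinylketene by Wolff rearrangement. This adds A5 in a [2+2] fashion, and on heating the cyclobutenone opens and recloses by 6π-electrocyclisation to the biaryl phenol A3.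
- For: the biaryl bond is never made as such, because C6 is attached to C5' from the start, so hindrance at C5' is irrelevant. The ring A oxygens emerge differentiated (free hydroxyl on C7, ethyl ether on C8a). On this point it is stronger than the chosen route, where both ring A oxygens are methyl ethers and are told apart only later by chelation in step 7.
- Against: A3 carries an ester at C4a', flanked by an ether and an aryl group, and converting such a benzoate into the 1,3-dicarbonyl chain of pyranone B is difficult. C4a is still unfunctionalised, so the acylation of the chosen route is needed anyway. A4 takes several steps to make, and A5 is volatile and costly.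
- Comparison: the chosen route reaches 10 from three simple building blocks in one step, with C4' already a ketone bearing its full chain.

**Alternative 3: folding a pyranone-masked polyketone into ring A.**
- Disconnection: the C4a–C5 bond of ring A, leading back to A7, a 4-pyranone (the future pyranone A) whose C8a carries a CH2–CO–C(aryl)=CH(OMe) chain, the aryl group being the complete 8'-methoxy unit B.
- Key step: acid should enolise the chain ketone towards the pyranone. C4a then attacks the methoxymethylene carbon C5, and loss of methanol aromatises ring A to the 8'-O-methyl ether A6.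
- For: the closure is late, metal-free and polyketide-like, and delivers the free C7 hydroxyl directly, so only one ether cleavage remains. Its endgame is shorter than that of the chosen route.
- Against: A7 is harder to make than the target. It needs an aryl-acetic type residue on the peri-hindered C5' of a finished pyranone B, acylation of a pyranone side-chain anion and a methoxymethylenation, all with base-sensitive pyranones present. C4a of a γ-pyranone is a weak nucleophile in acid, and the enol oxygen can compete for C5. The problem of attaching carbon to C5' is displaced, not solved.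
- Comparison: the chosen route solves the congested C5'/C4a' pair in a single operation and builds both pyranones by standard annulations.

Key step: step 3

## Route

Remark on the chemistry: the C6–C5' axis carries one ortho substituent on each ring and is taken to rotate freely, so no axial configuration is specified.

Step 1
Reactants: 1 1-bromo-2,4-dimethoxybenzene
Product: 2 2,4-dimethoxyphenylmagnesium bromide
Conditions: Mg turnings, I2 (cat.), THF, 40 °C to reflux; used as a titrated solution
Reagents that add atoms: magnesium, [Mg]
Why: Grignard formation by insertion of magnesium into the aryl C–Br bond; the electron-rich bromide needs iodine activation and gentle heating, and the ortho methoxy group stabilises the reagent by coordination.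

Step 2
Reactants: 3 4-phenylbut-1-yne
Product: 5 N-methoxy-N-methyl-5-phenylpent-2-ynamide, via lithium acetylide 4 (not isolated)
Conditions: n-BuLi, THF, −78 °C; then cannulated into ClC(O)N(OMe)Me, THF, −78 °C to 0 °C
Reagents that add atoms: N-methoxy-N-methylcarbamoyl chloride, CON(C)C(=O)Cl
Why: The terminal alkyne is deprotonated completely and the acetylide 4 displaces chloride from the carbamoyl chloride (nucleophilic acyl substitution). Adding 4 to the chloride keeps the more electrophilic acid chloride in excess, so the product amide is not attacked a second time.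

Step 3
Reactants: 6 1-fluoro-2,3-dimethoxybenzene; 2 2,4-dimethoxyphenylmagnesium bromide; 5 N-methoxy-N-methyl-5-phenylpent-2-ynamide
Product: 10 1-[6-(2,4-dimethoxyphenyl)-2,3-dimethoxyphenyl]-5-phenylpent-2-yn-1-one, via aryllithium 7 (not isolated), via aryne 8 (not isolated), via biarylmagnesium bromide 9 (not isolated)
Conditions: 6, n-BuLi (1.0 equiv), THF, −78 °C; cannulated slowly into 2 (2 equiv), THF, 0 °C to rt; then 5 (2.5 equiv), −20 °C to rt; poured into cold 1 M HCl
Reagents that add atoms: none
Why: n-BuLi should remove the ring hydrogen beside fluorine in 6, the most acidic one (fluorine acidifies its ortho position more than methoxy does, and in THF at −78 °C metalation next to fluorine is the faster process), to give 7. On entering the solution of 2 at 0 °C, 7 loses LiF and becomes 3,4-dimethoxybenzyne 8, formed in small portions in an excess of the arylmagnesium nucleophile. The methoxy group on C8a', next to the triple bond, withdraws electrons through the σ framework and distorts the aryne so that C5' is the more electrophilic carbon; the aryl group of 2 therefore bonds to C5' (bond C6–C5') and the carbanion appears at C4a', where the neighbouring oxygen stabilises it and holds the magnesium, giving 9. 9 then adds to the amide carbonyl of 5 to form a magnesium-chelated tetrahedral adduct that persists until the acid quench, so the ketone is released only on work-up and cannot be attacked twice (bond C4a'–C4'). The closest known reaction type is the addition of aryl Grignard reagents to arynes made from ortho-lithiated fluoroarenes with capture of the 2-biarylmagnesium halide by an electrophile, combined here with the ketone synthesis from N-methoxy-N-methyl amides. No ring is closed and no stereocentre is formed. The step needs regiocontrol in the aryne addition, which the C8a' methoxy group supplies, and carbonyl attack instead of conjugate attack on the ynamide, which a copper-free arylmagnesium reagent favours. Because the aryne is a high-energy and sterically undemanding electrophile, the congestion around C5' that would slow a cross-coupling matters little, and the cold acidic quench protonates the liberated N,O-dimethylhydroxylamine so that it cannot add to the ynone.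

Step 4
Reactants: 10 1-[6-(2,4-dimethoxyphenyl)-2,3-dimethoxyphenyl]-5-phenylpent-2-yn-1-one
Product: 11 1-[6-(2,4-dimethoxyphenyl)-2-hydroxy-3-methoxyphenyl]-5-phenylpent-2-yn-1-one
Conditions: BCl3 (1.2 equiv), CH2Cl2, −78 °C to −20 °C; aq. NaHCO3
Reagents that add atoms: none
Why: BCl3 binds the ketone oxygen and the neighbouring C8a' methoxy oxygen in a six-membered chelate, and chloride removes that methyl group only (chelation-controlled ether cleavage); the three other methyl ethers have no carbonyl beside them. Any 13 formed already here by attack of the C8a' oxygen on the Lewis-acid-activated ynone is the product of step 5 and is carried along.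

Step 5
Reactants: 11 1-[6-(2,4-dimethoxyphenyl)-2-hydroxy-3-methoxyphenyl]-5-phenylpent-2-yn-1-one
Product: 13 5-(2,4-dimethoxyphenyl)-8-methoxy-2-(2-phenylethyl)-4H-chromen-4-one, via enaminone 12 (not isolated)
Conditions: Et2NH (3 equiv), EtOH, rt to 50 °C
Reagents that add atoms: none
Why: Et2NH adds to the ynone (aza-Michael addition) to give enaminone 12, whose β-carbon is attacked by the C8a' phenol in an addition–elimination that expels the amine and closes O1'–C2'. This path allows only the 6-endo product, whereas direct base-mediated closure of such ynones can leak into 5-exo attack.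

Step 6
Reactants: 13 5-(2,4-dimethoxyphenyl)-8-methoxy-2-(2-phenylethyl)-4H-chromen-4-one
Product: 14 5-(5-acetyl-2,4-dimethoxyphenyl)-8-methoxy-2-(2-phenylethyl)-4H-chromen-4-one
Conditions: AcCl (1.5 equiv), AlCl3 (3 equiv), CH2Cl2, 0 °C
Reagents that add atoms: acetyl chloride, CC(=O)Cl
Why: Friedel–Crafts acetylation; C4a is para to the C7 ether and ortho to the C8a ether, C8 between the two ethers is shielded, and ring B and pyranone B are deactivated by the Lewis-acid-complexed carbonyl. Partial loss of the C8a methyl group at this stage does no harm because step 7 removes it.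

Step 7
Reactants: 14 5-(5-acetyl-2,4-dimethoxyphenyl)-8-methoxy-2-(2-phenylethyl)-4H-chromen-4-one
Product: 15 5-(5-acetyl-4-hydroxy-2-methoxyphenyl)-8-methoxy-2-(2-phenylethyl)-4H-chromen-4-one
Conditions: BCl3 (2.5 equiv), CH2Cl2, −78 °C to 0 °C; aq. NaHCO3
Reagents that add atoms: none
Why: The same chelation-controlled ether cleavage as in step 4: only the C8a methoxy group sits beside a ketone, while the C7 and C8' ethers have no carbonyl in reach. One extra equivalent of BCl3 is taken up by the pyranone carbonyl.

Step 8
Reactants: 15 5-(5-acetyl-4-hydroxy-2-methoxyphenyl)-8-methoxy-2-(2-phenylethyl)-4H-chromen-4-one; 16 ethyl 3-phenylpropanoate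
Product: 17 1-{2-hydroxy-4-methoxy-5-[8-methoxy-4-oxo-2-(2-phenylethyl)-4H-chromen-5-yl]phenyl}-5-phenylpentane-1,3-dione
Conditions: NaH (4 equiv), 16 (2 equiv), THF, reflux; cold dil. HCl
Reagents that add atoms: none
Why: Crossed Claisen condensation: NaH forms the phenoxide and then the methyl ketone enolate, which is acylated by ester 16, and deprotonation of the 1,3-diketone drives the equilibrium. The ketone is more acidic than the ester, so self-condensation of 16 is the minor path and is covered by the excess.

Step 9
Reactants: 17 1-{2-hydroxy-4-methoxy-5-[8-methoxy-4-oxo-2-(2-phenylethyl)-4H-chromen-5-yl]phenyl}-5-phenylpentane-1,3-dione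
Product: 18 7-methoxy-6-[8-methoxy-4-oxo-2-(2-phenylethyl)-4H-chromen-5-yl]-2-(2-phenylethyl)-4H-chromen-4-one
Conditions: conc. HCl (cat.), AcOH, 100 °C
Reagents that add atoms: none
Why: Acid-catalysed cyclodehydration, the closing step of the classical chromone synthesis: the C8a phenol adds to the C2 carbonyl and water is lost, and only a six-membered ring can form. The same acid should reclose pyranone B if the base of step 8 has opened it.

Step 10
Reactants: 18 7-methoxy-6-[8-methoxy-4-oxo-2-(2-phenylethyl)-4H-chromen-5-yl]-2-(2-phenylethyl)-4H-chromen-4-one
Product: 19 7-hydroxy-6-[8-hydroxy-4-oxo-2-(2-phenylethyl)-4H-chromen-5-yl]-2-(2-phenylethyl)-4H-chromen-4-one (target)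
Conditions: BBr3 (6 equiv), CH2Cl2, −78 °C to rt; MeOH, then aq. NaHCO3
Reagents that add atoms: none
Why: BBr3 cleaves both aryl methyl ethers (Lewis acid–base adduct, then bromide attack on the methyl group). The pyranones tolerate Lewis acids but bind reagent, hence the excess; hydrolysis of the borates frees the two phenols.

## Compound list

1 | 1-bromo-2,4-dimethoxybenzene | COc1ccc(Br)c(OC)c1 | starting material
2 | 2,4-dimethoxyphenylmagnesium bromide | COc1ccc([Mg]Br)c(OC)c1 | intermediate
3 | 4-phenylbut-1-yne | C#CCCc1ccccc1 | starting material
4 | lithium 4-phenylbut-1-yn-1-ide | [Li]C#CCCc1ccccc1 | intermediate (not isolated)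
5 | N-methoxy-N-methyl-5-phenylpent-2-ynamide | CON(C)C(=O)C#CCCc1ccccc1 | intermediate
6 | 1-fluoro-2,3-dimethoxybenzene | COc1cccc(F)c1OC | starting material
7 | (2-fluoro-3,4-dimethoxyphenyl)lithium | [Li]c1ccc(OC)c(OC)c1F | intermediate (not isolated)
8 | 3,4-dimethoxybenzyne (1,2-didehydro-3,4-dimethoxybenzene) | COC1=C(OC)C#CC=C1 | intermediate (not isolated)
9 | [6-(2,4-dimethoxyphenyl)-2,3-dimethoxyphenyl]magnesium bromide | COc1ccc(-c2ccc(OC)c(OC)c2[Mg]Br)c(OC)c1 | intermediate (not isolated)
10 | 1-[6-(2,4-dimethoxyphenyl)-2,3-dimethoxyphenyl]-5-phenylpent-2-yn-1-one | COc1ccc(-c2ccc(OC)c(OC)c2C(=O)C#CCCc2ccccc2)c(OC)c1 | intermediate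
11 | 1-[6-(2,4-dimethoxyphenyl)-2-hydroxy-3-methoxyphenyl]-5-phenylpent-2-yn-1-one | COc1ccc(-c2ccc(OC)c(O)c2C(=O)C#CCCc2ccccc2)c(OC)c1 | intermediate
12 | (E)-3-(diethylamino)-1-[6-(2,4-dimethoxyphenyl)-2-hydroxy-3-methoxyphenyl]-5-phenylpent-2-en-1-one | CCN(CC)/C(CCc1ccccc1)=C/C(=O)c1c(O)c(OC)ccc1-c1ccc(OC)cc1OC | intermediate (not isolated)
13 | 5-(2,4-dimethoxyphenyl)-8-methoxy-2-(2-phenylethyl)-4H-chromen-4-one | COc1ccc(-c2ccc(OC)c3oc(CCc4ccccc4)cc(=O)c23)c(OC)c1 | intermediate
14 | 5-(5-acetyl-2,4-dimethoxyphenyl)-8-methoxy-2-(2-phenylethyl)-4H-chromen-4-one | CC(=O)c1cc(-c2ccc(OC)c3oc(CCc4ccccc4)cc(=O)c23)c(OC)cc1OC | intermediate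
15 | 5-(5-acetyl-4-hydroxy-2-methoxyphenyl)-8-methoxy-2-(2-phenylethyl)-4H-chromen-4-one | CC(=O)c1cc(-c2ccc(OC)c3oc(CCc4ccccc4)cc(=O)c23)c(OC)cc1O | intermediate
16 | ethyl 3-phenylpropanoate | CCOC(=O)CCc1ccccc1 | starting material
17 | 1-{2-hydroxy-4-methoxy-5-[8-methoxy-4-oxo-2-(2-phenylethyl)-4H-chromen-5-yl]phenyl}-5-phenylpentane-1,3-dione | O=C(CCc1ccccc1)CC(=O)c1cc(-c2ccc(OC)c3oc(CCc4ccccc4)cc(=O)c23)c(OC)cc1O | intermediate
18 | 7-methoxy-6-[8-methoxy-4-oxo-2-(2-phenylethyl)-4H-chromen-5-yl]-2-(2-phenylethyl)-4H-chromen-4-one | COc1cc2oc(CCc3ccccc3)cc(=O)c2cc1-c1ccc(OC)c2oc(CCc3ccccc3)cc(=O)c12 | intermediate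
19 | 7-hydroxy-6-[8-hydroxy-4-oxo-2-(2-phenylethyl)-4H-chromen-5-yl]-2-(2-phenylethyl)-4H-chromen-4-one | O=c1cc(CCc2ccccc2)oc2cc(O)c(-c3ccc(O)c4oc(CCc5ccccc5)cc(=O)c34)cc12 | target

Total step count: 10. Longest linear sequence: 9 steps (step 1 or step 2, then steps 3 to 10).

## Steps least certain to work

**Step 3 (key step).** Three processes could lower the outcome.
- Metalation of 6 beside the C8' methoxy group instead of beside fluorine would give an aryllithium that cannot eliminate and is simply acylated.
- Capture of the aryne by 7 instead of by 2 would build oligoaryls.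
- Slow acylation of the doubly ortho-substituted arylmagnesium 9 would leave it to be protonated on work-up.

The excess of 2 also consumes amide, which is why 5 is used in excess; the simpler ynone from that side reaction is removed by chromatography.

If only the metalation site is at fault, the isomer 4-fluoro-1,2-dimethoxybenzene F1 is used in place of 6. Its hydrogen between fluorine and methoxy is the most acidic by any mechanism, and the aryllithium (6-fluoro-2,3-dimethoxyphenyl)lithium F2 eliminates LiF to the same aryne 8, so the route is rejoined at 8.

If the aryne step fails as a whole, the two bonds are made one after the other, setting out from 2: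
- 2 is quenched with B(OMe)3 and hydrolysed to (2,4-dimethoxyphenyl)boronic acid F3.
- F3 is coupled with commercial 6-bromo-2,3-dimethoxybenzaldehyde F4 (Pd(PPh3)4, a zerovalent palladium catalyst, K2CO3, dioxane–water, 90 °C) to 6-(2,4-dimethoxyphenyl)-2,3-dimethoxybenzaldehyde F5. This Suzuki coupling has only one ortho substituent on each partner.
- Acetylide 4 adds to F5 to give racemic 1-[6-(2,4-dimethoxyphenyl)-2,3-dimethoxyphenyl]-5-phenylpent-2-yn-1-ol F6.
- MnO2 in CH2Cl2 oxidises F6 to 10, where the route is rejoined.

If only the acylation of 9 is slow, 9 is quenched with DMF, which gives the same aldehyde F5.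

**Step 8.** The hydride base acts on a molecule that already contains pyranone B. Deprotonation of the CH2 group on C2' followed by acylation there, or opening of pyranone B at C2' by ethoxide, would compete with the desired Claisen condensation. Step 9 repairs ring opening but not the acylation. The fallback avoids strong base by building pyranone A as pyranone B was built, setting out from 13:
- N-iodosuccinimide with catalytic CF3CO2H in MeCN should iodinate C4a to give 5-(5-iodo-2,4-dimethoxyphenyl)-8-methoxy-2-(2-phenylethyl)-4H-chromen-4-one F7.
- Carbonylative Sonogashira coupling of F7 with 3 (PdCl2(PPh3)2, a divalent palladium precatalyst, Et3N, CO at 1 atm, THF) gives the ynone 1-{2,4-dimethoxy-5-[8-methoxy-4-oxo-2-(2-phenylethyl)-4H-chromen-5-yl]phenyl}-5-phenylpent-2-yn-1-one F8.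
- BCl3 removes the C8a methyl group by chelation to give the phenol 1-{2-hydroxy-4-methoxy-5-[8-methoxy-4-oxo-2-(2-phenylethyl)-4H-chromen-5-yl]phenyl}-5-phenylpent-2-yn-1-one F9.
- Et2NH in EtOH closes F9 as in step 5 and the route is rejoined at 18.

**Step 5.** The closure could stall at enaminone 12 or, if the amine path is slow, go partly by 5-exo attack of the phenoxide on the ynone; step 4 could also add HCl across the ynone. The fallback replaces the ynone by a 1,3-diketone, which can close only to the six-membered ring, setting out from 10:
- Et2NH adds to 10 to give (E)-3-(diethylamino)-1-[6-(2,4-dimethoxyphenyl)-2,3-dimethoxyphenyl]-5-phenylpent-2-en-1-one F10.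
- Aqueous HCl in THF hydrolyses F10 to 1-[6-(2,4-dimethoxyphenyl)-2,3-dimethoxyphenyl]-5-phenylpentane-1,3-dione F11.
- BCl3 cleaves the C8a' ether to 1-[6-(2,4-dimethoxyphenyl)-2-hydroxy-3-methoxyphenyl]-5-phenylpentane-1,3-dione F12.
- Acid cyclodehydration under the conditions of step 9 gives 13, where the route is rejoined.

**Step 6.** The Lewis acid is tied up by the pyranone carbonyl and the ethers, so acylation may be sluggish, and forcing it risks unselective ether cleavage or attack at C3' of pyranone B. The fallback installs the acetyl group by cross-coupling, setting out from 13: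
- Iodination gives F7 as described above.
- Stille coupling with tributyl(1-ethoxyethenyl)stannane (Pd(PPh3)4, a zerovalent palladium catalyst, toluene, 100 °C) gives the enol ether 5-[5-(1-ethoxyethenyl)-2,4-dimethoxyphenyl]-8-methoxy-2-(2-phenylethyl)-4H-chromen-4-one F13.
- Dilute aqueous HCl hydrolyses F13 to 14, where the route is rejoined.

## Further compounds

F1 | step 3 | 4-fluoro-1,2-dimethoxybenzene | COc1ccc(F)cc1OC
F2 | step 3 | (6-fluoro-2,3-dimethoxyphenyl)lithium | [Li]c1c(F)ccc(OC)c1OC
F3 | step 3 | (2,4-dimethoxyphenyl)boronic acid | COc1ccc(B(O)O)c(OC)c1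
F4 | step 3 | 6-bromo-2,3-dimethoxybenzaldehyde | COc1ccc(Br)c(C=O)c1OC
F5 | step 3 | 6-(2,4-dimethoxyphenyl)-2,3-dimethoxybenzaldehyde | COc1ccc(-c2ccc(OC)c(OC)c2C=O)c(OC)c1
F6 | step 3 | 1-[6-(2,4-dimethoxyphenyl)-2,3-dimethoxyphenyl]-5-phenylpent-2-yn-1-ol (racemic) | COc1ccc(-c2ccc(OC)c(OC)c2C(O)C#CCCc2ccccc2)c(OC)c1
F7 | step 8 | 5-(5-iodo-2,4-dimethoxyphenyl)-8-methoxy-2-(2-phenylethyl)-4H-chromen-4-one | COc1cc(OC)c(-c2ccc(OC)c3oc(CCc4ccccc4)cc(=O)c23)cc1I
F8 | step 8 | 1-{2,4-dimethoxy-5-[8-methoxy-4-oxo-2-(2-phenylethyl)-4H-chromen-5-yl]phenyl}-5-phenylpent-2-yn-1-one | COc1cc(OC)c(-c2ccc(OC)c3oc(CCc4ccccc4)cc(=O)c23)cc1C(=O)C#CCCc1ccccc1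
F9 | step 8 | 1-{2-hydroxy-4-methoxy-5-[8-methoxy-4-oxo-2-(2-phenylethyl)-4H-chromen-5-yl]phenyl}-5-phenylpent-2-yn-1-one | Oc1cc(OC)c(-c2ccc(OC)c3oc(CCc4ccccc4)cc(=O)c23)cc1C(=O)C#CCCc1ccccc1
F10 | step 5 | (E)-3-(diethylamino)-1-[6-(2,4-dimethoxyphenyl)-2,3-dimethoxyphenyl]-5-phenylpent-2-en-1-one | CCN(CC)/C(CCc1ccccc1)=C/C(=O)c1c(OC)c(OC)ccc1-c1ccc(OC)cc1OC
F11 | step 5 | 1-[6-(2,4-dimethoxyphenyl)-2,3-dimethoxyphenyl]-5-phenylpentane-1,3-dione | COc1ccc(-c2ccc(OC)c(OC)c2C(=O)CC(=O)CCc2ccccc2)c(OC)c1
F12 | step 5 | 1-[6-(2,4-dimethoxyphenyl)-2-hydroxy-3-methoxyphenyl]-5-phenylpentane-1,3-dione | COc1ccc(-c2ccc(OC)c(O)c2C(=O)CC(=O)CCc2ccccc2)c(OC)c1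
F13 | step 6 | 5-[5-(1-ethoxyethenyl)-2,4-dimethoxyphenyl]-8-methoxy-2-(2-phenylethyl)-4H-chromen-4-one | CCOC(=C)c1cc(-c2ccc(OC)c3oc(CCc4ccccc4)cc(=O)c23)c(OC)cc1OC
A1 | alternative 1 | 7-methoxy-6-[8-methoxy-2-(2-phenylethyl)-2H-chromen-5-yl]-2-(2-phenylethyl)-4H-chromen-4-one (racemic) | COc1cc2oc(CCc3ccccc3)cc(=O)c2cc1-c1ccc(OC)c2OC(CCc3ccccc3)C=Cc12
A2 | alternative 1 | 7-methoxy-6-{4-methoxy-3-[(5-phenylpent-1-yn-3-yl)oxy]phenyl}-2-(2-phenylethyl)-4H-chromen-4-one (racemic) | COc1cc2oc(CCc3ccccc3)cc(=O)c2cc1-c1ccc(OC)c(OC(CCc2ccccc2)C#C)c1
A3 | alternative 2 | methyl 6-(4-ethoxy-2-hydroxyphenyl)-2,3-dimethoxybenzoate | COC(=O)c1c(OC)c(OC)ccc1-c1ccc(OCC)cc1O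
A4 | alternative 2 | methyl 6-[(1E)-4-diazo-3-oxobut-1-en-1-yl]-2,3-dimethoxybenzoate | COC(=O)c1c(OC)c(OC)ccc1/C=C/C(=O)C=[N+]=[N-]
A5 | alternative 2 | ethoxyethyne | CCOC#C
A6 | alternative 3 | 7-hydroxy-6-[8-methoxy-4-oxo-2-(2-phenylethyl)-4H-chromen-5-yl]-2-(2-phenylethyl)-4H-chromen-4-one | O=c1cc(CCc2ccccc2)oc2cc(O)c(-c3ccc(OC)c4oc(CCc5ccccc5)cc(=O)c34)cc12
A7 | alternative 3 | 8-methoxy-5-{1-methoxy-3-oxo-4-[4-oxo-6-(2-phenylethyl)-4H-pyran-2-yl]but-1-en-2-yl}-2-(2-phenylethyl)-4H-chromen-4-one (mixture of double-bond isomers) | O=c1cc(CCc2ccccc2)oc(CC(=O)C(=COC)c2ccc(OC)c3oc(CCc4ccccc4)cc(=O)c23)c1
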